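## Structural features

The target is a 2-arylbenzofuran: a benzo ring (ring A, C3a to C7a) is fused to a furan ring, and furan C2 carries a 3-hydroxy-4-methoxyphenyl ring (ring B). The furan is fully substituted (aryl on C2, methoxyl on C3, C3a and C7a shared with ring A). Ring A bears a free phenol on C6 and a prenyl chain on C5, ortho to each other, with C4 and C7 unsubstituted. There is no stereocentre and no stereogenic double bond, so every problem is one of regiochemistry and chemoselectivity. The fragile groups are the ortho-prenylphenol (acid closes it to a 2,2-dimethylchroman, quinone oxidants turn it into a chromene), the 3-methoxyfuran (an electron-rich aromatic enol ether) and the two phenols on an easily oxidised π-system. The real difficulty is twofold: a furan with oxygen on C3 next to an aryl group on C2, and a prenyl group that must sit on C5 and not on C7. The key step uses the fact that O1, C2 and C7a of the furan map onto O1, C5 and C2 of an oxazole, while C3 with its methoxyl and C3a map onto the two carbons of a methoxyalkyne. The four-atom chain C7–C6–C5–C4 that links the two then becomes ring A, with the C6 oxygen and the C5 prenyl group already in place.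

## Logic of the disconnections

25 to 24: the two aryl O–Si bonds are cut. Both phenols are masked by the same silyl group so that one fluoride treatment ends the synthesis. A silyl ether is preferred over an acetal-type group on ring B because its removal needs no acid, which the ortho-prenylphenol and the 3-methoxyfuran of 25 would not tolerate well. The forward step must only avoid free phenoxide in air.

24 to 23 to 22: ring A is taken back to the dihydro level by adding hydrogen to C4 and C5. A palladium-enolate dehydrogenation of 22 is not planned, because 22 enolises toward C7 (conjugation with the furan) and palladium on C7 has no β-hydrogen on C7a. Instead 22 is converted into the silyl dienol ether 23, and a quinone removes hydride from C4 and a proton from C5. This works for either enol ether regioisomer and gives the new phenol already silylated, so that it cannot be oxidised on to a chromene. The demand is exact stoichiometry of the oxidant.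

22 to 20 (key disconnection): the bonds C2–C3 and C3a–C7a are cut and the elements of acetonitrile are added back across C2 and C7a. This turns the furan into an oxazole and C3/C3a into a methoxyalkyne, and opens ring A to an acyclic ketone chain. Two rings and the whole substitution pattern of the benzofuran are traded for one linear, racemic precursor. The forward step must make an electron-rich alkyne react with the oxazole before the ynol ether decomposes, and in preference to the prenyl double bond. Compounds 20 and 22 keep the required skeletons; only the phenol protecting group on ring B is a silyl ether.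

20 to 17 plus 18: the bond between C5 (ring numbering) and the prenyl CH2 is cut. Adding the prenyl group last keeps the chain-building chemistry free of a second alkene and uses the 1,3-dianion of 17, whose terminal carbanion is the more reactive site. The demand is regioselective alkylation at C3 of the hexynone and not at C1.

17 to 16 to 8 plus 14: the C7–C6 bond (ring numbering) is cut between the oxazole 2-methyl carbon and an aldehyde carbon, with the ketone taken back to a carbinol. The acyl partner is held at the aldehyde level on purpose. A carboxylic acid on this chain could not be carried, since carboxylic acids add across ynol ethers, and this rules out any route through the free 5-methoxypent-4-ynoic acid. The demand is a neutral oxidation of 16 that leaves the ynol ether alone.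

14 to 13 to 12 to 9 plus 10: the propargylic C4–C3a bond (ring numbering) is cut, giving a methoxyacetylide and a three-carbon bromide with a silyl-protected alcohol. The acetylide is made in the flask from 9, so no volatile alkoxyacetylene is handled. The methyl ether is kept because, unlike an ethyl or tert-butyl ether, it has no β-hydrogen and cannot fragment thermally to a ketene and an alkene before the key step. The demand is that the alkylation, deprotection and oxidation all stay basic or neutral.

8 to 7 to 2 plus 4, then 2 to 1 and 4 to 3: the oxazole is opened at O1–C5 to an α-acetamido ketone (cyclodehydration in the forward sense). The aryl–carbonyl bond is then cut to an aryl Grignard reagent and a Weinreb amide. The 4-methyl group of 8 comes from alanine and leaves later as harmless acetonitrile; the 2-methyl group comes from the acetyl group and becomes C7. The demand is a cyclodehydration mild enough for the aryl silyl ether.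

## Other disconnections considered

Alternative 1: The furan ring is cut at O1–C2 and C2–C3. In the forward sense the ylide from the benzylic sulfonium salt A3 would add to the aldehyde carbon of the prenylated salicylaldehyde A2 (C2–C3). The neighbouring phenoxide would then displace the sulfide leaving group at the benzylic carbon (O1–C2), directly or by way of the epoxide, to give the trans-dihydrobenzofuranol A1. Oxidation of A1 to the benzofuranone A4, O-methylation of its enol and removal of both acetal groups would complete the synthesis.
- In its favour: both aromatic rings are bought as arenes, so no aromatisation is needed. The plan is convergent and ionic at or below room temperature. Its ring-forming event belongs to a reaction family with close analogy, which is a clear advantage over the chosen plan, whose key step has none.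
- Against it here: the prenyl group of A2 must first be placed selectively at one of two activated ring positions. C3 arrives at the alcohol level, so an oxidation and an ambident methylation follow, and the enolate of A4 can be methylated at the doubly activated C2 instead of at oxygen. Two stereocentres are made in A1 only to be erased. If closure runs through the epoxide it is a 5-endo opening that relies on benzylic activation. The final double deprotection is acidic, beside an ortho-prenylphenol.
- Comparison: on structure the chosen plan brings the C3 methoxyl in at its final oxidation level and fixes the prenyl position by construction, while alternative 1 has to correct C3 afterwards. On mechanism alternative 1 is the better supported. On step count the two are about equal, with alternative 1 perhaps one or two steps shorter.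

Alternative 2: Ring A is cut at C5–C6, and C6 is traced back through a Wolff rearrangement to the diazoketone A6. A6 is a furan that carries the aryl group, the methoxyl, a Z-configured dienyl chain and the diazoacetyl group. Irradiation would remove the diazo nitrogen, the furyl group would migrate to give a furylketene, and a 6π-electrocyclisation between the ketene carbon and the far carbon of the Z-alkene would close ring A. The dienone would tautomerise to the phenol A5.
- In its favour: ring A would appear directly as the phenol with no separate oxidation, which is better than the chosen plan on that point. The prenyl position is fixed by the alkene. The conditions are neutral. The last deprotection is by fluoride, the equal of the chosen plan. Both halves of the mechanism (Wolff rearrangement, dienylketene electrocyclisation) are well-established reaction types.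
- Against it here: A6 is a tetrasubstituted furan with four different groups, so the 2-aryl-3-methoxyfuran problem is moved into the precursor and not solved. The Z-alkene can isomerise under the same irradiation, and the E-isomer cannot cyclise. The ketene can dimerise or be trapped. A diazoketone has to be made and handled.
- Comparison: on structure and step count the chosen plan should be shorter, because its oxazole is made in four steps from simple materials. On mechanism alternative 2 is the safer ring-A closure but needs the harder precursor.

Alternative 3: Ring A is cut at C7–C7a. The precursor A8 is a 5-aryl tetronate methyl ether whose C3 carries a Z-enone side chain ending in a methyl ketone. Base would form the methyl ketone enolate, whose carbon (C7) would attack the lactone carbonyl (C7a). Dehydration and a proton shift from C2 would then make both the furan and ring A aromatic and give A7.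
- In its favour: the chemistry is ionic and uses simple reagents. The C3 methoxyl comes from O-methylation of a tetronic acid. Ring A is formed at the phenol oxidation level without an oxidant and without high temperature; on both points it is better than the chosen plan.
- Against it here: the lactone carbonyl is a vinylogous carbonate and a poor electrophile. The tetrahedral adduct can collapse by expelling the ring oxygen instead of dehydrating, which would open the lactone. The C2 hydrogen of A8 (benzylic and γ to the lactone carbonyl) should be more acidic than the methyl ketone, so the base may form the 2-oxyfuran anion first. The enone must be Z. A7 still needs an acidic deprotection next to the prenylphenol.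
- Comparison: step count is about equal. On structure both plans carry the C3 methoxyl through unchanged. On mechanism alternative 3 has more competing ionic pathways in its key step, whereas the chosen plan has one main question, the rate of the cycloaddition.

Key step: step 11

Assumption (remark on the chemistry): all chiral intermediates are used as racemates or diastereomer mixtures. This is sufficient because every stereocentre of the route (the α-carbon of 4 and 7, the carbinol carbon of 16, C5 of 20 to 23) becomes an sp2 centre before the achiral target 25 is reached.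

## Route

Step 1
Reactants: 1 5-bromo-2-methoxyphenol
Product: 2 (5-bromo-2-methoxyphenoxy)triisopropylsilane
Conditions: TIPSCl, imidazole, DMF, rt
Reagents that add atoms: chlorotriisopropylsilane, CC(C)[Si](Cl)(C(C)C)C(C)C
Why: Imidazole-promoted silylation of a phenol; the triisopropylsilyl ether should survive organomagnesium reagents, lithium amides and heat, and is removed at the end by fluoride without acid.

Step 2
Reactants: 3 N-acetylalanine (racemic)
Product: 4 2-acetamido-N-methoxy-N-methylpropanamide (racemic)
Conditions: MeNHOMe·HCl, EDC·HCl, N-methylmorpholine, CH2Cl2, 0 °C to rt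
Reagents that add atoms: N,O-dimethylhydroxylamine hydrochloride, CNOC.Cl
Why: Carbodiimide amide coupling to the Weinreb amide; loss of configuration at the α-carbon is irrelevant because this carbon becomes sp2 C4 of the oxazole.

Step 3
Reactants: 2 (5-bromo-2-methoxyphenoxy)triisopropylsilane; 4 2-acetamido-N-methoxy-N-methylpropanamide
Product: 7 N-{1-[4-methoxy-3-(triisopropylsilyloxy)phenyl]-1-oxopropan-2-yl}acetamide (racemic), via aryl Grignard reagent 5 (not isolated), via chloromagnesium amidate 6 (not isolated)
Conditions: 2, Mg, THF, 45 °C; 4, i-PrMgCl, THF, −20 °C; mix, −20 °C to rt; aq NH4Cl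
Reagents that add atoms: none
Why: Weinreb ketone synthesis; deprotonating the amide N–H first with i-PrMgCl spares the aryl Grignard reagent, and the chelated tetrahedral adduct prevents a second addition. The C–Mg bond is meta to the silyloxy group, so no silyl migration is expected.

Step 4
Reactants: 7 N-{1-[4-methoxy-3-(triisopropylsilyloxy)phenyl]-1-oxopropan-2-yl}acetamide
Product: 8 5-[4-methoxy-3-(triisopropylsilyloxy)phenyl]-2,4-dimethyl-1,3-oxazole
Conditions: PPh3, I2, Et3N, CH2Cl2, 0 °C to rt
Reagents that add atoms: none
Why: Robinson–Gabriel cyclodehydration in its Ph3P/I2/Et3N variant, in which the amide oxygen closes onto the activated ketone carbon (O1–C5) with loss of Ph3P=O; the basic medium should spare the aryl silyl ether that mineral-acid conditions would endanger.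

Step 5
Reactants: 9 2-chloro-1,1-dimethoxyethane; 10 (3-bromopropoxy)(tert-butyl)dimethylsilane
Product: 12 tert-butyl[(5-methoxypent-4-yn-1-yl)oxy]dimethylsilane, via sodium methoxyacetylide 11 (not isolated)
Conditions: 9, NaNH2 (3 equiv), liq. NH3, −33 °C; then 10, THF, −33 °C to rt
Reagents that add atoms: none
Why: Double elimination (methanol, then HCl) from the α-chloroacetal and deprotonation give the sodium alkoxyacetylide, which is alkylated by a primary bromide in liquid ammonia (SN2), the classical entry to 1-alkoxyalk-1-ynes. All the amide base is consumed, and the alkyl silyl ether is inert to it.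

Step 6
Reactants: 12 tert-butyl[(5-methoxypent-4-yn-1-yl)oxy]dimethylsilane
Product: 13 5-methoxypent-4-yn-1-ol
Conditions: n-Bu4NF, THF, 0 °C
Reagents that add atoms: none
Why: Fluoride desilylation under basic conditions, which the acid-sensitive ynol ether should tolerate; work-up and chromatography are kept basic (Et3N-treated silica).

Step 7
Reactants: 13 5-methoxypent-4-yn-1-ol
Product: 14 5-methoxypent-4-ynal
Conditions: (n-Pr)4N[RuO4] (5 mol%), NMO, 4 Å MS, CH2Cl2, rt
Reagents that add atoms: none
Why: Ley–Griffith oxidation; it is neutral, forms no carboxylic acid by-product that could add to the ynol ether, and stops at the aldehyde in the presence of molecular sieves.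

Step 8
Reactants: 8 5-[4-methoxy-3-(triisopropylsilyloxy)phenyl]-2,4-dimethyl-1,3-oxazole; 14 5-methoxypent-4-ynal
Product: 16 6-methoxy-1-{5-[4-methoxy-3-(triisopropylsilyloxy)phenyl]-4-methyl-1,3-oxazol-2-yl}hex-5-yn-2-ol (racemic), via 2-(lithiomethyl)oxazole 15 (not isolated)
Conditions: 8, LiN(i-Pr)2, THF, −78 °C; then 14, −78 °C; aq NH4Cl
Reagents that add atoms: none
Why: Lateral lithiation of the 2-methyl group of the oxazole (the most acidic C–H, since C5 is blocked and the 4-methyl is far less acidic) followed by 1,2-addition to the aldehyde; the new carbinol centre is not controlled and is oxidised in the next step.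

Step 9
Reactants: 16 6-methoxy-1-{5-[4-methoxy-3-(triisopropylsilyloxy)phenyl]-4-methyl-1,3-oxazol-2-yl}hex-5-yn-2-ol
Product: 17 6-methoxy-1-{5-[4-methoxy-3-(triisopropylsilyloxy)phenyl]-4-methyl-1,3-oxazol-2-yl}hex-5-yn-2-one
Conditions: (n-Pr)4N[RuO4] (5 mol%), NMO, 4 Å MS, CH2Cl2, 0 °C to rt
Reagents that add atoms: none
Why: Ley–Griffith oxidation of the secondary alcohol to the ketone under neutral conditions that the ynol ether and the aryl silyl ether should survive.

Step 10
Reactants: 17 6-methoxy-1-{5-[4-methoxy-3-(triisopropylsilyloxy)phenyl]-4-methyl-1,3-oxazol-2-yl}hex-5-yn-2-one; 18 1-bromo-3-methylbut-2-ene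
Product: 20 6-methoxy-1-{5-[4-methoxy-3-(triisopropylsilyloxy)phenyl]-4-methyl-1,3-oxazol-2-yl}-3-(3-methylbut-2-en-1-yl)hex-5-yn-2-one (racemic), via dilithium dianion 19 (not isolated)
Conditions: LiN(i-Pr)2 (2.2 equiv), THF, −78 to −20 °C; then 18 (1.0 equiv), −78 to −40 °C; aq NH4Cl
Reagents that add atoms: none
Why: 1,3-Dianion alkylation of the acetoacetate type: the first equivalent of base forms the chelated enolate at C1 (between oxazole and carbonyl), the second removes a proton from C3, and the more basic C3 carbanion attacks the allylic bromide. The new stereocentre is racemic and later becomes aromatic C5.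

Step 11
Reactants: 20 6-methoxy-1-{5-[4-methoxy-3-(triisopropylsilyloxy)phenyl]-4-methyl-1,3-oxazol-2-yl}-3-(3-methylbut-2-en-1-yl)hex-5-yn-2-one
Product: 22 3-methoxy-2-[4-methoxy-3-(triisopropylsilyloxy)phenyl]-5-(3-methylbut-2-en-1-yl)-4,5-dihydro-1-benzofuran-6(7H)-one (racemic), via oxygen-bridged cycloadduct 21 (not isolated)
Conditions: mesitylene (0.01 M, degassed), BHT (5 mol%), 165 °C, Ar, base-washed glass
Reagents that add atoms: none
Why: Proposed new method: on heating, the oxazole of 20 should act as a 2-azadiene across C2 and C5 and the tethered methoxyalkyne as dienophile, so that the alkyne carbon remote from oxygen bonds to oxazole C2 (future C3a–C7a) and the methoxy-bearing carbon bonds to the aryl-bearing C5 (future C2–C3), giving the oxygen-bridged adduct 21, which then loses acetonitrile (N3, C4 and its methyl) by cycloreversion to leave the aromatic furan of 22. The closest known reaction type is the intramolecular oxazole–alkyne Diels–Alder/retro-Diels–Alder furan annulation with nitrile extrusion, which is established for ynones and unactivated alkynes but not for a 1-alkoxyalkyne. The polarity should help, because the nucleophilic β-carbon of the ynol ether is the one that must bond to the electrophilic C2 of the azadiene, and the tether demands the same orientation. The furan ring is made by the (4+2)/retro-(4+2) pair, and the carbocycle closes in the same event as a six-membered ring through the four-atom tether C7–C6–C5–C4 that joins a diene terminus to the dienophile; the sp2 ketone carbon and the branch at C5 favour the folded conformer. No stereocentre is created: C5 is carried through as a racemate and the bridgehead centres of 21 vanish on cycloreversion. The step needs chemoselectivity for the alkyne over the prenyl double bond, which sits at the same distance from the oxazole; the trisubstituted alkene would have to bond its dimethyl-bearing carbon to the aryl-bearing C5 and its adduct cannot aromatise by nitrile loss, so that path stays reversible, whereas nitrile loss makes the alkyne path irreversible. High dilution, an aprotic non-polar solvent and the absence of acid are chosen to keep the ynol ether from adding the enol form of the ketone.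

Step 12
Reactants: 22 3-methoxy-2-[4-methoxy-3-(triisopropylsilyloxy)phenyl]-5-(3-methylbut-2-en-1-yl)-4,5-dihydro-1-benzofuran-6(7H)-one
Product: 23 3-methoxy-2-[4-methoxy-3-(triisopropylsilyloxy)phenyl]-5-(3-methylbut-2-en-1-yl)-6-(triisopropylsilyloxy)-4,5-dihydro-1-benzofuran (racemic)
Conditions: TIPSOTf, Et3N, CH2Cl2, 0 °C
Reagents that add atoms: triisopropylsilyl trifluoromethanesulfonate, CC(C)[Si](OS(=O)(=O)C(F)(F)F)(C(C)C)C(C)C
Why: Soft enolisation with a silyl triflate and an amine should give the dienol ether conjugated with the furan (C6=C7); any C5=C6 regioisomer is an equally good substrate for the next step.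

Step 13
Reactants: 23 3-methoxy-2-[4-methoxy-3-(triisopropylsilyloxy)phenyl]-5-(3-methylbut-2-en-1-yl)-6-(triisopropylsilyloxy)-4,5-dihydro-1-benzofuran
Product: 24 3-methoxy-2-[4-methoxy-3-(triisopropylsilyloxy)phenyl]-5-(3-methylbut-2-en-1-yl)-6-(triisopropylsilyloxy)-1-benzofuran
Conditions: DDQ (1.05 equiv), 2,4,6-collidine, PhMe, 0 °C
Reagents that add atoms: none
Why: Quinone dehydrogenation of a dihydroaromatic silyl enol ether: hydride abstraction from C4 gives a cation stabilised by the furan and the silyloxy group (the arenium ion of 24), which loses the C5 proton. The silyl group stays on oxygen, so the new phenol is never free to be oxidised to a chromene, and the C5 stereocentre is removed.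

Step 14
Reactants: 24 3-methoxy-2-[4-methoxy-3-(triisopropylsilyloxy)phenyl]-5-(3-methylbut-2-en-1-yl)-6-(triisopropylsilyloxy)-1-benzofuran
Product: 25 5-[6-hydroxy-3-methoxy-5-(3-methylbut-2-en-1-yl)-1-benzofuran-2-yl]-2-methoxyphenol (target)
Conditions: n-Bu4NF, AcOH, THF, 0 °C
Reagents that add atoms: none
Why: Fluoride cleaves both aryl silyl ethers in one operation; acetic acid protonates the phenoxides so they are not air-oxidised, and is too weak to cyclise the ortho-prenylphenol or hydrolyse the 3-methoxyfuran.

## Compound list

1 | 5-bromo-2-methoxyphenol | COc1ccc(Br)cc1O | starting material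
2 | (5-bromo-2-methoxyphenoxy)triisopropylsilane | COc1ccc(Br)cc1O[Si](C(C)C)(C(C)C)C(C)C | intermediate
3 | N-acetylalanine (racemic) | CC(NC(C)=O)C(=O)O | starting material
4 | 2-acetamido-N-methoxy-N-methylpropanamide (racemic) | CC(NC(C)=O)C(=O)N(C)OC | intermediate
5 | [4-methoxy-3-(triisopropylsilyloxy)phenyl]magnesium bromide | COc1ccc([Mg]Br)cc1O[Si](C(C)C)(C(C)C)C(C)C | intermediate (not isolated)
6 | N-chloromagnesium salt of 2-acetamido-N-methoxy-N-methylpropanamide | CC(N([Mg]Cl)C(C)=O)C(=O)N(C)OC | intermediate (not isolated)
7 | N-{1-[4-methoxy-3-(triisopropylsilyloxy)phenyl]-1-oxopropan-2-yl}acetamide (racemic) | CC(NC(C)=O)C(=O)c1ccc(OC)c(O[Si](C(C)C)(C(C)C)C(C)C)c1 | intermediate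
8 | 5-[4-methoxy-3-(triisopropylsilyloxy)phenyl]-2,4-dimethyl-1,3-oxazole | Cc1nc(C)c(-c2ccc(OC)c(O[Si](C(C)C)(C(C)C)C(C)C)c2)o1 | intermediate
9 | 2-chloro-1,1-dimethoxyethane | COC(CCl)OC | starting material
10 | (3-bromopropoxy)(tert-butyl)dimethylsilane | CC(C)(C)[Si](C)(C)OCCCBr | starting material
11 | sodium methoxyacetylide | [Na+].[C-]#COC | intermediate (not isolated)
12 | tert-butyl[(5-methoxypent-4-yn-1-yl)oxy]dimethylsilane | COC#CCCCO[Si](C)(C)C(C)(C)C | intermediate
13 | 5-methoxypent-4-yn-1-ol | COC#CCCCO | intermediate
14 | 5-methoxypent-4-ynal | COC#CCCC=O | intermediate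
15 | 2-(lithiomethyl)-5-[4-methoxy-3-(triisopropylsilyloxy)phenyl]-4-methyl-1,3-oxazole | [Li]Cc1nc(C)c(-c2ccc(OC)c(O[Si](C(C)C)(C(C)C)C(C)C)c2)o1 | intermediate (not isolated)
16 | 6-methoxy-1-{5-[4-methoxy-3-(triisopropylsilyloxy)phenyl]-4-methyl-1,3-oxazol-2-yl}hex-5-yn-2-ol (racemic) | COC#CCCC(O)Cc1nc(C)c(-c2ccc(OC)c(O[Si](C(C)C)(C(C)C)C(C)C)c2)o1 | intermediate
17 | 6-methoxy-1-{5-[4-methoxy-3-(triisopropylsilyloxy)phenyl]-4-methyl-1,3-oxazol-2-yl}hex-5-yn-2-one | COC#CCCC(=O)Cc1nc(C)c(-c2ccc(OC)c(O[Si](C(C)C)(C(C)C)C(C)C)c2)o1 | intermediate
18 | 1-bromo-3-methylbut-2-ene | CC(C)=CCBr | starting material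
19 | dilithium 1,3-dianion of ketone 17 | [Li+].[Li+].COC#CC[CH-]C([O-])=Cc1nc(C)c(-c2ccc(OC)c(O[Si](C(C)C)(C(C)C)C(C)C)c2)o1 | intermediate (not isolated)
20 | 6-methoxy-1-{5-[4-methoxy-3-(triisopropylsilyloxy)phenyl]-4-methyl-1,3-oxazol-2-yl}-3-(3-methylbut-2-en-1-yl)hex-5-yn-2-one (racemic) | COC#CCC(CC=C(C)C)C(=O)Cc1nc(C)c(-c2ccc(OC)c(O[Si](C(C)C)(C(C)C)C(C)C)c2)o1 | intermediate
21 | 7-oxa-2-azabicyclo[2.2.1]hepta-2,5-diene cycloadduct fused to the cyclohexanone (diastereomer mixture) | O=C1CC23OC(c4ccc(OC)c(O[Si](C(C)C)(C(C)C)C(C)C)c4)(C(C)=N2)C(OC)=C3CC1CC=C(C)C | intermediate (not isolated)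
22 | 3-methoxy-2-[4-methoxy-3-(triisopropylsilyloxy)phenyl]-5-(3-methylbut-2-en-1-yl)-4,5-dihydro-1-benzofuran-6(7H)-one (racemic) | COc1ccc(-c2oc3c(c2OC)CC(CC=C(C)C)C(=O)C3)cc1O[Si](C(C)C)(C(C)C)C(C)C | intermediate
23 | 3-methoxy-2-[4-methoxy-3-(triisopropylsilyloxy)phenyl]-5-(3-methylbut-2-en-1-yl)-6-(triisopropylsilyloxy)-4,5-dihydro-1-benzofuran (racemic) | COc1ccc(-c2oc3c(c2OC)CC(CC=C(C)C)C(O[Si](C(C)C)(C(C)C)C(C)C)=C3)cc1O[Si](C(C)C)(C(C)C)C(C)C | intermediate
24 | 3-methoxy-2-[4-methoxy-3-(triisopropylsilyloxy)phenyl]-5-(3-methylbut-2-en-1-yl)-6-(triisopropylsilyloxy)-1-benzofuran | COc1ccc(-c2oc3cc(O[Si](C(C)C)(C(C)C)C(C)C)c(CC=C(C)C)cc3c2OC)cc1O[Si](C(C)C)(C(C)C)C(C)C | intermediate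
25 | 5-[6-hydroxy-3-methoxy-5-(3-methylbut-2-en-1-yl)-1-benzofuran-2-yl]-2-methoxyphenol | COc1ccc(-c2oc3cc(O)c(CC=C(C)C)cc3c2OC)cc1O | target

## Step count and least certain steps

Total step count: 14. Longest linear sequence: 10 steps (steps 1, 3, 4, 8, 9, 10, 11, 12, 13, 14; the branch through steps 5, 6 and 7 is equally long).

Step 11 (key step, proposed new method). The cycloaddition may be too slow at temperatures the substrate survives, because both partners are electron-rich. The enol form of the β-keto oxazole may add its O–H across the ynol ether faster than the ring closes. The prenyl double bond may compete as dienophile. The fallback uses known reactions only, sets out from 2 and returns at 24.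
- 4-Bromobenzene-1,3-diol is acylated with chloroacetonitrile under Houben–Hoesch conditions (ZnCl2, HCl, Et2O; then hot water), para to one hydroxyl, to give 1-(5-bromo-2,4-dihydroxyphenyl)-2-chloroethan-1-one F1.
- NaOAc in hot ethanol closes F1 by intramolecular O-alkylation to 5-bromo-6-hydroxy-1-benzofuran-3(2H)-one F2.
- Silylation (TIPSCl, imidazole, DMF) gives 5-bromo-6-(triisopropylsilyloxy)-1-benzofuran-3(2H)-one F3.
- O-Methylation of its potassium enolate (KN(SiMe3)2, THF, −78 °C; dimethyl sulfate) gives 5-bromo-3-methoxy-6-(triisopropylsilyloxy)-1-benzofuran F4.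
- Stille coupling with tributyl(3-methylbut-2-en-1-yl)stannane (Pd(PPh3)4, DMF, 90 °C) gives 3-methoxy-5-(3-methylbut-2-en-1-yl)-6-(triisopropylsilyloxy)-1-benzofuran F5.
- Lithiation at C2 (n-BuLi, THF, −78 °C) and transmetalation with ZnCl2 give the 2-benzofuranylzinc chloride F6.
- Negishi coupling of F6 with aryl bromide 2 (Pd(OAc)2, SPhos, THF, 60 °C) gives 24, after which step 14 is run unchanged.

Step 5. Substitution by the sparingly soluble sodium acetylide on bromide 10 in ammonia may be slow, leaving room for ammonolysis or elimination of the bromide. The fallback sets out from 9 and returns at 13, replacing steps 5 and 6 by ring opening of an unprotected three-carbon unit. Compound 9 is treated with NaNH2 in liquid NH3 as before, the salt is protonated with cold aqueous NH4Cl, and methoxyethyne F7 (boiling near room temperature) is distilled into cold THF. n-BuLi at −78 °C gives lithium methoxyacetylide F8, which opens oxetane in the presence of BF3·OEt2 at −78 °C to give 13 directly.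

Step 10. Alkylation may occur at C1 or on oxygen instead of at C3, a second alkylation may follow, or the excess amide base may isomerise the ynol ether to an allenyl ether. The fallback sets out from 14 and returns at 20, putting the prenyl group in before the oxazole is attached, at a carbon that has no rival site.
- Aldehyde 14 and 1,1-dimethylhydrazine give the N,N-dimethylhydrazone F9.
- Deprotonation with LiN(i-Pr)2 and alkylation of the aza-enolate with 18 give the α-prenylated hydrazone F10.
- Buffered aqueous Cu(OAc)2 in THF at pH 7 releases 5-methoxy-2-(3-methylbut-2-en-1-yl)pent-4-ynal F11.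
- Addition of 15 under the conditions of step 8 gives the carbinol F12 as a diastereomer mixture, and oxidation under the conditions of step 9 gives 20.

Step 13. The oxidant may go on to abstract hydride from the benzylic, allylic CH2 of the prenyl group in the product, or may attack the electron-rich 3-methoxyfuran. Early loss of the enol silyl group would expose a phenol to chromene formation. The fallback sets out from 22 and returns at 25, replacing hydride abstraction by a palladium-enolate dehydrogenation of the ketone itself. Compound 22 is heated with catalytic Pd(O2CCF3)2 and 2-(dimethylamino)pyridine under O2 in DMSO at 60 °C. A palladium enolate formed reversibly at C5 can undergo β-hydride elimination toward C4, and the dienone tautomerises to 3-methoxy-2-[4-methoxy-3-(triisopropylsilyloxy)phenyl]-5-(3-methylbut-2-en-1-yl)-1-benzofuran-6-ol F13. Desilylation with n-Bu4NF and AcOH as in step 14 then gives 25.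

## Further compounds

F1 | step 11 | 1-(5-bromo-2,4-dihydroxyphenyl)-2-chloroethan-1-one | O=C(CCl)c1cc(Br)c(O)cc1O
F2 | step 11 | 5-bromo-6-hydroxy-1-benzofuran-3(2H)-one | O=C1COc2cc(O)c(Br)cc21
F3 | step 11 | 5-bromo-6-(triisopropylsilyloxy)-1-benzofuran-3(2H)-one | O=C1COc2cc(O[Si](C(C)C)(C(C)C)C(C)C)c(Br)cc21
F4 | step 11 | 5-bromo-3-methoxy-6-(triisopropylsilyloxy)-1-benzofuran | COc1coc2cc(O[Si](C(C)C)(C(C)C)C(C)C)c(Br)cc12
F5 | step 11 | 3-methoxy-5-(3-methylbut-2-en-1-yl)-6-(triisopropylsilyloxy)-1-benzofuran | COc1coc2cc(O[Si](C(C)C)(C(C)C)C(C)C)c(CC=C(C)C)cc12
F6 | step 11 | chloro[3-methoxy-5-(3-methylbut-2-en-1-yl)-6-(triisopropylsilyloxy)-1-benzofuran-2-yl]zinc | COc1c([Zn]Cl)oc2cc(O[Si](C(C)C)(C(C)C)C(C)C)c(CC=C(C)C)cc12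
F7 | step 5 | methoxyethyne | C#COC
F8 | step 5 | lithium methoxyacetylide | [Li+].[C-]#COC
F9 | step 10 | (E)-1-(5-methoxypent-4-yn-1-ylidene)-2,2-dimethylhydrazine | COC#CCC/C=N/N(C)C
F10 | step 10 | (E)-1-[5-methoxy-2-(3-methylbut-2-en-1-yl)pent-4-yn-1-ylidene]-2,2-dimethylhydrazine (racemic) | COC#CCC(CC=C(C)C)/C=N/N(C)C
F11 | step 10 | 5-methoxy-2-(3-methylbut-2-en-1-yl)pent-4-ynal (racemic) | COC#CCC(CC=C(C)C)C=O
F12 | step 10 | 6-methoxy-1-{5-[4-methoxy-3-(triisopropylsilyloxy)phenyl]-4-methyl-1,3-oxazol-2-yl}-3-(3-methylbut-2-en-1-yl)hex-5-yn-2-ol (diastereomer mixture) | COC#CCC(CC=C(C)C)C(O)Cc1nc(C)c(-c2ccc(OC)c(O[Si](C(C)C)(C(C)C)C(C)C)c2)o1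
F13 | step 13 | 3-methoxy-2-[4-methoxy-3-(triisopropylsilyloxy)phenyl]-5-(3-methylbut-2-en-1-yl)-1-benzofuran-6-ol | COc1ccc(-c2oc3cc(O)c(CC=C(C)C)cc3c2OC)cc1O[Si](C(C)C)(C(C)C)C(C)C
A1 | alternative 1 | trans-2-[4-methoxy-3-(methoxymethoxy)phenyl]-6-(methoxymethoxy)-5-(3-methylbut-2-en-1-yl)-2,3-dihydro-1-benzofuran-3-ol (racemic, one enantiomer drawn) | O[C@H]1c2cc(CC=C(C)C)c(OCOC)cc2O[C@@H]1c1ccc(OC)c(OCOC)c1
A2 | alternative 1 | 2-hydroxy-4-(methoxymethoxy)-5-(3-methylbut-2-en-1-yl)benzaldehyde | O=Cc1cc(CC=C(C)C)c(OCOC)cc1O
A3 | alternative 1 | {[4-methoxy-3-(methoxymethoxy)phenyl]methyl}dimethylsulfonium bromide | C[S+](C)Cc1ccc(OC)c(OCOC)c1.[Br-]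
A4 | alternative 1 | 2-[4-methoxy-3-(methoxymethoxy)phenyl]-6-(methoxymethoxy)-5-(3-methylbut-2-en-1-yl)-1-benzofuran-3(2H)-one (racemic) | O=C1C(c2ccc(OC)c(OCOC)c2)Oc2cc(OCOC)c(CC=C(C)C)cc21
A5 | alternative 2 | 2-{3-[(tert-butyldimethylsilyl)oxy]-4-methoxyphenyl}-3-methoxy-5-(3-methylbut-2-en-1-yl)-1-benzofuran-6-ol | COc1ccc(-c2oc3cc(O)c(CC=C(C)C)cc3c2OC)cc1O[Si](C)(C)C(C)(C)C
A6 | alternative 2 | 1-{5-[3-(tert-butyldimethylsilyloxy)-4-methoxyphenyl]-4-methoxy-3-[(1Z)-5-methylhexa-1,4-dien-1-yl]furan-2-yl}-2-diazoethan-1-one | COc1ccc(-c2oc(C(=O)C=[N+]=[N-])c(/C=C\CC=C(C)C)c2OC)cc1O[Si](C)(C)C(C)(C)C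
A7 | alternative 3 | 3-methoxy-2-[4-methoxy-3-(methoxymethoxy)phenyl]-5-(3-methylbut-2-en-1-yl)-1-benzofuran-6-ol | COCOc1cc(-c2oc3cc(O)c(CC=C(C)C)cc3c2OC)ccc1OC
A8 | alternative 3 | 3-[(1Z)-2-acetyl-5-methylhexa-1,4-dien-1-yl]-4-methoxy-5-[4-methoxy-3-(methoxymethoxy)phenyl]furan-2(5H)-one (racemic) | COCOc1cc(C2OC(=O)C(/C=C(/CC=C(C)C)C(C)=O)=C2OC)ccc1OC
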